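**Plan**

Labdane numbering is used: ring A = C1–C5 and C10, ring B = C5–C10, chain C11–C16 on C9. The target is (13S)-labd-7-ene-3β,15-diyl diformate.
Retrosynthetic cuts, in order: the two formate C–O bonds; C8–C17 (methyl placed on the enol triflate of the 17-nor-8-ketone); the C9–C10 bond of ring B, returned to a C8–C10 bond (retro-semipinacol), which shrinks ring B to the cyclopentane C5–C6–C7–C8–C10 and puts C9 outside the ring; last, C8=C9 (Wittig).
Enabling feature: in ring B the chain-bearing C9 lies between the quaternary C10 and C8, the one ring carbon that can be a carbonyl. C10–C9H(chain)–C8(=O) is therefore the product pattern of a 1,2-shift of C10 from a C8 carbinol to an ionising C9, and the contracted skeleton is the angular-methyl hydrindane of the Hajos–Parrish ketone.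
Forward order: ring A and the five-membered forerunner of ring B arrive together. Ring A is dressed (4,4-Me2, 3β-O, 5α-H), the citronellol-derived chain is joined at C8, C9 is armed, ring B grows from five to six members, C8=O becomes C7=C8–CH3, and the formates come last.
Stereochemistry: C10 comes from (S)-Hajos–Parrish ketone and C13 from (S)-citronellol. C3 and C5 are set by attack on the α face, since the 4β and 10β methyl groups block the β face. C9 is set by equilibration next to the C8 ketone (equatorial chain).

Key step: step 14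

Remark: α/β mean the face opposite to / the same as the C10 methyl group. Labdane numbers are kept for the hydrindanes, in which C8 is bonded directly to C10. TBS = tert-butyldimethylsilyl. Both chiral starting materials are assumed to be purchased in high enantiomeric purity.

**Step 1**
Reactants: 1 (S)-(+)-Hajos–Parrish ketone
Product: 2 C8 ethylene ketal of 1 (C3 enone free)
Conditions: HOCH2CH2OH, p-TsOH·H2O (cat.), 4 Å MS, CH2Cl2, rt
Reagents that add atoms: ethylene glycol OCCO
Why: Acid-catalysed ketalisation is kinetically selective for the saturated cyclopentanone over the less electrophilic conjugated carbonyl, as in the monoketalisation of this class of bicyclic enediones, and touches no stereocentre.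

**Step 2**
Reactants: 2 C8 ethylene ketal
Product: 4 gem-dimethyl β,γ-enone ketal (4,4-Me2; C5=C6), via monomethyl enone 3 (not isolated)
Conditions: KOt-Bu (2.5 equiv), MeI (excess), t-BuOH/THF, 0 °C to rt
Reagents that add atoms: iodomethane CI
Why: Deconjugative double α-alkylation of a 4-en-3-one: KOt-Bu forms the extended dienolate by removing a C6 proton, methylation occurs twice at C4 and the alkene ends at C5=C6, the classical 4,4-dimethylation of bicyclic and steroidal enones, with the ketal masking C8.

**Step 3**
Reactants: 4 gem-dimethyl β,γ-enone ketal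
Product: 5 3β-alcohol
Conditions: NaBH4, MeOH, 0 °C
Reagents that add atoms: none
Why: Borohydride reduction of a 4,4-dimethyl-3-ketone: the axial 4β- and 10β-methyl groups close the β face, so hydride should arrive axially from the α face and set the equatorial 3β-alcohol.

**Step 4**
Reactants: 5 3β-alcohol
Product: 6 3β-TBS ether
Conditions: TBSCl, imidazole, DMF, 50 °C
Reagents that add atoms: tert-butyldimethylsilyl chloride CC(C)(C)[Si](C)(C)Cl
Why: Imidazole-promoted silylation protects the neopentyl-type secondary alcohol (gentle heating offsets the hindrance) without touching a stereocentre.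

**Step 5**
Reactants: 6 3β-TBS ether
Product: 7 trans-hydrindane ketal (5α-H)
Conditions: H2 (5 bar), Pd/C, EtOAc, rt
Reagents that add atoms: none
Why: Heterogeneous syn-hydrogenation of the C5=C6 alkene should occur from the α face because the axial 4β- and 10β-methyl groups flank C5 on the β face, which sets 5α-H and the trans fusion as in the hydrogenation of 4,4-dimethyl-5-ene steroids.

**Step 6**
Reactants: 7 trans-hydrindane ketal
Product: 8 trans-hydrindan-8-one (3β-OTBS; 4,4,10β-Me3; 5α-H)
Conditions: p-TsOH·H2O (cat.), THF/H2O, 45 °C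
Reagents that add atoms: water O
Why: Acid-catalysed ketal hydrolysis frees the C8 ketone, the hindered secondary TBS ether should survive the mild aqueous acid, and no epimerisable centre lies next to the carbonyl group.

**Step 7**
Reactants: 9 (S)-(−)-citronellol
Product: 10 (S)-citronellyl TBS ether
Conditions: TBSCl, imidazole, CH2Cl2, 0 °C to rt
Reagents that add atoms: tert-butyldimethylsilyl chloride CC(C)(C)[Si](C)(C)Cl
Why: Standard silylation of the primary alcohol (future C15–O) leaves the stereocentre that becomes C13 untouched.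

**Step 8**
Reactants: 10 (S)-citronellyl TBS ether
Product: 12 (S)-6-(TBSO)-4-methylhexan-1-ol, via aldehyde 11 (not isolated)
Conditions: O3, CH2Cl2/MeOH, −78 °C; then NaBH4, −78 °C to rt
Reagents that add atoms: ozone [O-][O+]=O
Why: Ozonolysis cleaves the only alkene, and borohydride reduction of the peroxidic products and of aldehyde 11 in the same flask gives the primary alcohol whose carbinol carbon is the future C9.

**Step 9**
Reactants: 12 (S)-6-(TBSO)-4-methylhexan-1-ol
Product: 13 (S)-6-(TBSO)-4-methylhexyl iodide
Conditions: I2, PPh3, imidazole, CH2Cl2, 0 °C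
Reagents that add atoms: iodine II
Why: Appel-type iodination (SN2 on the alkoxyphosphonium ion at a primary carbon) is buffered by imidazole and spares the silyl ether.

**Step 10**
Reactants: 13 iodide
Product: 14 (S)-[6-(TBSO)-4-methylhexyl]triphenylphosphonium iodide
Conditions: PPh3, MeCN, 80 °C
Reagents that add atoms: triphenylphosphine c1ccccc1P(c1ccccc1)c1ccccc1
Why: SN2 quaternisation of PPh3 by the unhindered primary iodide gives the Wittig salt.

**Step 11**
Reactants: 8 trans-hydrindan-8-one; 14 phosphonium iodide
Product: 16 (Z)-8(9)-alkene (C11 cis to C10), via phosphorane 15 (not isolated)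
Conditions: 14 (2 equiv), KOt-Bu, THF, rt; then 8, reflux
Reagents that add atoms: none
Why: Wittig olefination of the cyclopentanone next to the angular methyl group with a non-stabilised ylide, as in the alkylidenation of 17-oxo steroids, should join C8 to C9 and give the (Z)-alkene under kinetic control.

**Step 12**
Reactants: 16 (Z)-8(9)-alkene
Product: 17 (8R,9S)-8α,9-diol
Conditions: OsO4 (5 mol %), NMO, MeSO2NH2, acetone/H2O, rt
Reagents that add atoms: osmium tetroxide O=[Os](=O)(=O)=O; N-methylmorpholine N-oxide C[N+]1([O-])CCOCC1; water O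
Why: Upjohn-type catalytic syn-dihydroxylation should add to the exocyclic alkene from the α face, away from the 10β-methyl group as with 17(20)-ene steroids, which sets 8α-OH (8R) and, through the Z geometry, 9S.

**Step 13**
Reactants: 17 8α,9-diol
Product: 18 9-mesylate (8α-OH free)
Conditions: MsCl, Et3N, CH2Cl2, −10 °C
Reagents that add atoms: methanesulfonyl chloride CS(=O)(=O)Cl
Why: Selective sulfonylation takes the secondary C9 hydroxyl and leaves the tertiary C8 hydroxyl, and C9 keeps its configuration because only the O–H bond is broken.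

**Step 14**
Reactants: 18 9-mesylate
Product: 21 3β,15-bis(TBSO)-17-norlabdan-8-one (5α-H; 9α-H; 13S), via aluminium alkoxide 19 (not isolated), via 9-epi ketone 20 (not isolated)
Conditions: Et2AlCl (2.5 equiv), CH2Cl2, −78 to 0 °C; aq. potassium sodium tartrate; crude product, NaOMe (cat.), MeOH/THF, 40 °C
Reagents that add atoms: none
Why: Et2AlCl turns the tertiary 8α-OH into an aluminium alkoxide whose metal also binds the mesylate, so that ionisation of the C9–O bond is concerted with a suprafacial 1,2-shift of C10 from C8 to C9 while the alkoxide oxygen closes down to the C8 carbonyl (semipinacol rearrangement). The closest known reactions are the organoaluminium-promoted pinacol-type rearrangement of 2-hydroxy mesylates and the D-homoannulation of 17α-hydroxy-20-sulfonyloxy pregnanes, which share the angular-methyl hydrindane environment. No ring is closed by cyclisation: the cyclopentane C5–C6–C7–C8–C10 takes up C9 between C8 and C10 and becomes the six-membered ring B, which forges the hindered C9–C10 bond and is driven by C=O formation and by relief of cyclopentane eclipsing and of the C8/C10 congestion. The step needs migration of C10 rather than C7 and no epoxide closure: in the (8R,9S) isomer the only chelatable rotamer that keeps the C11 chain off the ring and away from the 10β-methyl group holds the mesylate antiperiplanar to C8–C10, the quaternary C10 is also the better migrating group, and the epoxide-forming rotamer (O anti to OMs) cannot chelate. C10 migrates with retention and C9 is inverted, which gives the axial 9-epimer 20; C9 is then α to the new ketone, so catalytic NaOMe should equilibrate it to the equatorial 9β-chain (9α-H) of 21.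

**Step 15**
Reactants: 21 17-norlabdan-8-one
Product: 23 Δ7-enol triflate, via potassium enolate 22 (not isolated)
Conditions: KN(SiMe3)2, THF, −78 °C; then PhNTf2, −78 to 0 °C
Reagents that add atoms: N-phenylbis(trifluoromethanesulfonimide) O=S(=O)(N(c1ccccc1)S(=O)(=O)C(F)(F)F)C(F)(F)F
Why: Kinetic deprotonation of a 2-alkylcyclohexanone by a bulky amide base removes a C7 methylene proton rather than the hindered C9 methine proton, and O-triflation fixes the alkene at C7=C8 without disturbing C9.

**Step 16**
Reactants: 23 Δ7-enol triflate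
Product: 24 labd-7-ene-3β,15-diol bis-TBS ether
Conditions: MeMgBr, Fe(acac)3 (5 mol %), THF/NMP, −30 to 0 °C
Reagents that add atoms: methylmagnesium bromide C[Mg]Br
Why: Iron-catalysed Kumada-type cross-coupling of an alkenyl triflate with MeMgBr replaces OTf by the C17 methyl group with the alkene held at C7=C8, and the silyl ethers are inert.

**Step 17**
Reactants: 24 bis-TBS ether
Product: 25 (13S)-labd-7-ene-3β,15-diol
Conditions: HF·pyridine, THF, 0 to 40 °C
Reagents that add atoms: none
Why: Fluoride-driven desilylation removes both TBS groups in one operation under conditions too mild to move the trisubstituted alkene.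

**Step 18**
Reactants: 25 diol
Product: 26 (13S)-labd-7-ene-3β,15-diyl diformate (target)
Conditions: acetic formic anhydride, pyridine, CH2Cl2, 0 °C to rt
Reagents that add atoms: acetic formic anhydride CC(=O)OC=O
Why: O-Formylation with the mixed anhydride occurs at its more electrophilic and smaller formyl carbonyl, which can reach the hindered 3β-OH as well as the primary 15-OH, and the basic medium avoids acid-induced alkene migration.

**Compound list**

1 | (S)-(+)-Hajos–Parrish ketone, (7aS)-7a-methyl-2,3,7,7a-tetrahydro-1H-indene-1,5(6H)-dione | C[C@]12CCC(=O)C=C1CCC2=O | starting material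
2 | C8 ethylene ketal of 1 (C3 enone free) | C[C@]12CCC(=O)C=C1CCC23OCCO3 | intermediate
3 | 4-methyl-4-en-3-one ketal (monomethyl enone, not isolated) | C[C@]12CCC(=O)C(C)=C1CCC23OCCO3 | intermediate
4 | 4,4-dimethyl-5-en-3-one ketal (C5=C6 in the five-membered ring) | C[C@]12CCC(=O)C(C)(C)C1=CCC23OCCO3 | intermediate
5 | 3β-alcohol of 4 | C[C@]12CC[C@H](O)C(C)(C)C1=CCC23OCCO3 | intermediate
6 | 3β-TBS ether of 5 | C[C@]12CC[C@H](O[Si](C)(C)C(C)(C)C)C(C)(C)C1=CCC23OCCO3 | intermediate
7 | trans-hydrindane ketal (3β-OTBS, 5α-H, 10β-Me) | C[C@]12CC[C@H](O[Si](C)(C)C(C)(C)C)C(C)(C)[C@@H]1CCC23OCCO3 | intermediate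
8 | trans-hydrindan-8-one (3β-OTBS, 4,4,10β-Me3, 5α-H) | C[C@]12CC[C@H](O[Si](C)(C)C(C)(C)C)C(C)(C)[C@@H]1CCC2=O | intermediate
9 | (S)-(−)-citronellol | CC(C)=CCC[C@H](C)CCO | starting material
10 | (S)-citronellyl TBS ether | CC(C)=CCC[C@H](C)CCO[Si](C)(C)C(C)(C)C | intermediate
11 | (S)-6-(TBSO)-4-methylhexanal (not isolated) | O=CCC[C@H](C)CCO[Si](C)(C)C(C)(C)C | intermediate
12 | (S)-6-(TBSO)-4-methylhexan-1-ol | OCCC[C@H](C)CCO[Si](C)(C)C(C)(C)C | intermediate
13 | (S)-6-(TBSO)-4-methylhexyl iodide | ICCC[C@H](C)CCO[Si](C)(C)C(C)(C)C | intermediate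
14 | (S)-[6-(TBSO)-4-methylhexyl]triphenylphosphonium iodide | [I-].c1ccccc1[P+](c1ccccc1)(c1ccccc1)CCC[C@H](C)CCO[Si](C)(C)C(C)(C)C | intermediate
15 | corresponding alkylidenetriphenylphosphorane (not isolated) | c1ccccc1P(c1ccccc1)(c1ccccc1)=CCC[C@H](C)CCO[Si](C)(C)C(C)(C)C | intermediate
16 | (Z)-8(9)-alkylidene hydrindane (C11 cis to C10; 3β,15-bis-OTBS; 13S) | CC(C)(C)[Si](C)(C)OCC[C@@H](C)CC/C=C1/CC[C@H]2C(C)(C)[C@@H](O[Si](C)(C)C(C)(C)C)CC[C@]12C | intermediate
17 | (8R,9S)-8α,9-diol | CC(C)(C)[Si](C)(C)OCC[C@@H](C)CC[C@H](O)[C@@]1(O)CC[C@H]2C(C)(C)[C@@H](O[Si](C)(C)C(C)(C)C)CC[C@]12C | intermediate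
18 | (8R,9S)-9-mesyloxy-8α-ol | CC(C)(C)[Si](C)(C)OCC[C@@H](C)CC[C@H](OS(C)(=O)=O)[C@@]1(O)CC[C@H]2C(C)(C)[C@@H](O[Si](C)(C)C(C)(C)C)CC[C@]12C | intermediate
19 | chloro(ethyl)aluminium 8α-alkoxide of 18 (not isolated) | CC(C)(C)[Si](C)(C)OCC[C@@H](C)CC[C@H](OS(C)(=O)=O)[C@@]1(O[Al](Cl)CC)CC[C@H]2C(C)(C)[C@@H](O[Si](C)(C)C(C)(C)C)CC[C@]12C | intermediate
20 | 9-epi-3β,15-bis(TBSO)-17-norlabdan-8-one (9β-H, axial chain; not isolated) | O=C1CC[C@H]2C(C)(C)[C@@H](O[Si](C)(C)C(C)(C)C)CC[C@]2(C)[C@@H]1CC[C@H](C)CCO[Si](C)(C)C(C)(C)C | intermediate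
21 | 3β,15-bis(TBSO)-17-norlabdan-8-one (5α-H, 9α-H, 10β-Me, 13S) | O=C1CC[C@H]2C(C)(C)[C@@H](O[Si](C)(C)C(C)(C)C)CC[C@]2(C)[C@H]1CC[C@H](C)CCO[Si](C)(C)C(C)(C)C | intermediate
22 | potassium Δ7-enolate of 21 (not isolated) | [K+].[O-]C1=CC[C@H]2C(C)(C)[C@@H](O[Si](C)(C)C(C)(C)C)CC[C@]2(C)[C@H]1CC[C@H](C)CCO[Si](C)(C)C(C)(C)C | intermediate
23 | Δ7-enol triflate of 21 | O=S(=O)(OC1=CC[C@H]2C(C)(C)[C@@H](O[Si](C)(C)C(C)(C)C)CC[C@]2(C)[C@H]1CC[C@H](C)CCO[Si](C)(C)C(C)(C)C)C(F)(F)F | intermediate
24 | (13S)-labd-7-ene-3β,15-diol bis-TBS ether | CC1=CC[C@H]2C(C)(C)[C@@H](O[Si](C)(C)C(C)(C)C)CC[C@]2(C)[C@H]1CC[C@H](C)CCO[Si](C)(C)C(C)(C)C | intermediate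
25 | (13S)-labd-7-ene-3β,15-diol | CC1=CC[C@H]2C(C)(C)[C@@H](O)CC[C@]2(C)[C@H]1CC[C@H](C)CCO | intermediate
26 | (13S)-labd-7-ene-3β,15-diyl diformate | CC1=CC[C@H]2C(C)(C)[C@@H](OC=O)CC[C@]2(C)[C@H]1CC[C@H](C)CCOC=O | target

**Step count and risks**

Total step count: 18.
Longest linear sequence: 14 (steps 1–6 and 11–18).

Steps most likely to fail:

Step 14. The alkoxide oxygen may displace the mesylate, closing the 8,9-epoxide, which would later open to the unexpanded 9-ketone. C7 may migrate in place of C10, or aluminium may transfer ethyl or hydride to the new ketone. The fallback replaces sulfonate ionisation by a thermodynamically driven acyloin shift; it sets out from diol 17 and comes back at ketone 21. Parikh–Doering oxidation (SO3·pyridine, DMSO, Et3N) of the secondary C9 alcohol should give the 8α-hydroxy-9-ketone F1. Base-induced α-ketol rearrangement (KOH, MeOH, rt), the reaction type of the D-homoannulation of 17α-hydroxy-20-oxo pregnanes, should move C10 from C8 to the C9 carbonyl carbon and give the ring-expanded 9-hydroxy-8-ketone F2. F2 is drawn as the 9β-alcohol expected from the anti-dipole alkoxide rotamer, and its C9 configuration is erased in the next operation. SmI2 (THF, HMPA, MeOH) should cleave the C9–O bond α to the ketone, and protonation of the enolate followed by NaOMe equilibration leads to 21.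

Step 11. The basic ylide may enolise the ketone, addition next to the quaternary C10 may be slow, or the Z geometry on which step 14 relies may be eroded. The fallback is a stepwise Horner–Wittig olefination with a separable adduct; it sets out from iodide 13 and ketone 8 and comes back at alkene 16. Michaelis–Arbuzov reaction of 13 with ethyl diphenylphosphinite (120 °C) should give the alkyldiphenylphosphine oxide F3. Lithiation (n-BuLi, THF, −78 °C) and low-temperature addition to 8 from the α face should give β-hydroxy phosphine oxides. The diastereomer with 8β-OH and the C9 configuration that places C11 next to C10 in the syn-periplanar O/P rotamer, the β-hydroxy phosphine oxide F4, is separated. Its stereospecific syn elimination (NaH, DMF, 50 °C) should give geometrically pure 16.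

Step 5. Hydrogen uptake at the shielded trisubstituted alkene may be slow, the alkene may migrate on the catalyst, or hydrogen may be delivered to the wrong face.

**Further compounds**

F1 | step 14 | 8α-hydroxy-9-oxo hydrindane (α-ketol; 3β,15-bis-OTBS) | CC(C)(C)[Si](C)(C)OCC[C@@H](C)CCC(=O)[C@@]1(O)CC[C@H]2C(C)(C)[C@@H](O[Si](C)(C)C(C)(C)C)CC[C@]12C
F2 | step 14 | 9β-hydroxy-3β,15-bis(TBSO)-17-norlabdan-8-one | O=C1CC[C@H]2C(C)(C)[C@@H](O[Si](C)(C)C(C)(C)C)CC[C@]2(C)[C@]1(O)CC[C@H](C)CCO[Si](C)(C)C(C)(C)C
F3 | step 11 | (S)-[6-(TBSO)-4-methylhexyl]diphenylphosphine oxide | O=P(c1ccccc1)(c1ccccc1)CCC[C@H](C)CCO[Si](C)(C)C(C)(C)C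
F4 | step 11 | 8β-hydroxy-9-(diphenylphosphinoyl) adduct of 8 (diastereomer leading to the Z alkene) | CC(C)(C)[Si](C)(C)OCC[C@@H](C)CC[C@@H](P(=O)(c3ccccc3)c3ccccc3)[C@]1(O)CC[C@H]2C(C)(C)[C@@H](O[Si](C)(C)C(C)(C)C)CC[C@]12C
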